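**Retrosynthetic overview**

1. The target holds two trans-2,3-diaryl-2,3-dihydrobenzofurans joined by the bond C3(ring A)–C6(ring B): ring A carries the styryl group at C6 and the 4-hydroxyphenyl group at C2, ring B carries the 2,4-dihydroxyphenyl group at C2 and the 3,5-dihydroxyphenyl group at C3.
2. Ring B: O1–C2 and C2–C3 are cut together, back to an o-quinone methide (O1–C7a–C3a–C3) and a chiral sulfonium aryl-methylide that brings C2 with its aryl group ([4+1] annulation: C–C bond first, then the ring closes at O1–C2).
3. Enabling feature: in ring B, O1 is a phenolic oxygen ortho to C3a and C3 is a benzylic methine, so O1–C7a–C3a–C3 can be unmasked as an o-quinone methide. C3a lies between two equivalent oxygens (O1 and the oxygen on C4), so one is spent as a Boc trigger and either closes to the same ring. C2 bears an electron-rich aryl group, which suits both the ylide and the displacement.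
4. The o-quinone methide precursors are O-Boc diaryl carbinols made from an aryllithium and one common 4-bromo-2,6-dioxygenated benzaldehyde. Its bromine serves once for the stilbene (Heck reaction) and once, in ring B, as the lithium handle for ring A.
5. Order of ring formation: ring B (racemic carbinol to one enantiomer under reagent control), then ring A in the same way (both carbinol epimers to one diastereomer), then acidolysis of all phenol protecting groups.

Key step: step 8

Assumption (chemistry): (1S,4S,5S)-isothiocineole is taken to be S-benzylated on its exo lone pair (the one pointing away from the three-carbon bridge) and its aryl-methylides to react with the aryl group syn to the sulfur lone pair and the electrophile entering from the bridgehead side; after invertive ring closure this corresponds to (2R). If a model annulation shows the opposite sense, the (1R,4R,5R)-sulfide replaces it with no other change.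

**Route**

Step 1
Reactants: 1 4-bromo-2,6-dimethoxybenzaldehyde
Product: 2 4-bromo-2,6-dihydroxybenzaldehyde
Conditions: BBr3 (2.5 equiv), CH2Cl2, −78 to 23 °C; then H2O
Reagents that add atoms: none
Why: Lewis-acid cleavage of the two aryl methyl ethers, helped by chelation to the ortho formyl group, should leave the aryl bromide and the aldehyde untouched; no stereocentre is involved.

Step 2
Reactants: 2 4-bromo-2,6-dihydroxybenzaldehyde
Product: 3 4-bromo-2-hydroxy-6-(methoxymethoxy)benzaldehyde
Conditions: MOMCl (1.05 equiv), i-Pr2NEt (1.2 equiv), CH2Cl2, 0 °C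
Reagents that add atoms: chloromethyl methyl ether (MOMCl), COCCl
Why: Williamson-type O-alkylation should stop at the mono-ether, because the remaining hydroxyl is held in a hydrogen bond to the formyl group; the two hydroxyls are equivalent, so only one mono-ether exists.

Step 3
Reactants: 3 4-bromo-2-hydroxy-6-(methoxymethoxy)benzaldehyde
Product: 4 tert-butyl 5-bromo-2-formyl-3-(methoxymethoxy)phenyl carbonate
Conditions: Boc2O (1.2 equiv), DMAP (5 mol%), i-Pr2NEt (1.2 equiv), THF, 0 to 23 °C
Reagents that add atoms: di-tert-butyl dicarbonate (Boc2O), CC(C)(C)OC(=O)OC(=O)OC(C)(C)C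
Why: DMAP-catalysed O-acylation of the chelated phenol installs the carbonate that later acts as the internal trigger for o-quinone methide release.

Step 4
Reactants: 5 5-bromobenzene-1,3-diol
Product: 6 1-bromo-3,5-bis(methoxymethoxy)benzene
Conditions: MOMCl (2.5 equiv), i-Pr2NEt (3 equiv), CH2Cl2, 0 to 23 °C
Reagents that add atoms: chloromethyl methyl ether (MOMCl), COCCl
Why: Twofold Williamson-type etherification protects both phenols as acetals that tolerate organolithium reagents and strong amide bases.

Step 5
Reactants: 6 1-bromo-3,5-bis(methoxymethoxy)benzene; 4 tert-butyl 5-bromo-2-formyl-3-(methoxymethoxy)phenyl carbonate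
Product: 8 tert-butyl 5-bromo-2-[[3,5-bis(methoxymethoxy)phenyl](hydroxy)methyl]-3-(methoxymethoxy)phenyl carbonate (racemic), via 3,5-bis(methoxymethoxy)phenyllithium 7 (not isolated)
Conditions: n-BuLi (1.05 equiv), THF, −78 °C; then 4, −78 °C; AcOH, −78 °C
Reagents that add atoms: none
Why: Bromine–lithium exchange and 1,2-addition of the aryllithium to the aldehyde should outrun attack on the tert-butyl carbonate and on the aryl bromide, and protonation of the lithium alkoxide at −78 °C keeps the Boc group on the phenol; the carbinol centre is racemic and is erased in step 8.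

Step 6
Reactants: 9 2,4-bis(methoxymethoxy)benzaldehyde
Product: 10 [2,4-bis(methoxymethoxy)phenyl]methanol
Conditions: NaBH4 (0.5 equiv), MeOH, 0 °C
Reagents that add atoms: none
Why: Borohydride reduction of the aldehyde gives the benzylic alcohol without touching the acetals.

Step 7
Reactants: 10 [2,4-bis(methoxymethoxy)phenyl]methanol; 11 (1S,4S,5S)-isothiocineole
Product: 12 (1S,4S,5S)-6-[2,4-bis(methoxymethoxy)benzyl]-4,7,7-trimethyl-6-thiabicyclo[3.2.1]octan-6-ium tetrafluoroborate (benzyl group exo on sulfur)
Conditions: 11 (1.1 equiv), i-Pr2NEt (1.3 equiv), Ms2O (1.1 equiv), CH2Cl2, −40 to 0 °C; then aq NaBF4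
Reagents that add atoms: sodium tetrafluoroborate, [Na+].F[B-](F)(F)F
Why: The benzylic mesylate formed in the flask is captured at once by the thioether (S-alkylation), which avoids strong acid next to the MOM acetals; alkylation on the less hindered exo lone pair should give one sulfonium diastereomer, and anion exchange gives a salt that can be recrystallised.

Step 8
Reactants: 8 tert-butyl 5-bromo-2-[[3,5-bis(methoxymethoxy)phenyl](hydroxy)methyl]-3-(methoxymethoxy)phenyl carbonate; 12 isothiocineolium tetrafluoroborate
Product: 16 (2R,3R)-6-bromo-2-[2,4-bis(methoxymethoxy)phenyl]-3-[3,5-bis(methoxymethoxy)phenyl]-4-(methoxymethoxy)-2,3-dihydrobenzofuran, via sulfonium ylide 13 (not isolated), via o-quinone methide 14 (not isolated), via phenolate sulfonium betaine 15 (not isolated)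
Conditions: 12 (1.3 equiv), KN(SiMe3)2 (1.25 equiv), THF, −78 °C; then 8 (1.0 equiv); then KN(SiMe3)2 (1.05 equiv), −78 to −20 °C
Reagents that add atoms: none
Why: Proposed new method: deprotonation of carbinol 8 moves the Boc group from the phenolic to the benzylic oxygen and expels tert-butyl carbonate, so that o-quinone methide 14 is released at low temperature next to ylide 13; the ylide carbon adds to the exocyclic carbon (the future C3) to give betaine 15, and the phenolate oxygen O1 then displaces the sulfide at C2 with inversion, which closes ring B. The closest known reaction types are the [4+1] annulation of in situ o-quinone methides with sulfonium ylides and with ammonium ylides that carry a chiral amine as leaving group, the cyclopropanation of p-quinone methides with benzylsulfonium ylides, and the asymmetric epoxidation of aldehydes with isothiocineole-derived aryl-methylides; new is the union of a chiral sulfonium aryl-methylide with an o-quinone methide. Ring B closes in the 5-exo-tet mode (O1 onto C2, sulfide as exocyclic leaving group). C2 is controlled by the sulfide (one sulfonium diastereomer, ylide aryl syn to the sulfur lone pair, electrophile entering from the bridgehead side away from the gem-dimethyl group, then inversion), and C3 is fixed in the C–C bond-forming event, where the o-quinone methide is expected to approach with its 3,5-disubstituted aryl group anti to the ylide aryl group, the arrangement that leads directly to the anti-periplanar betaine and the trans ring. The step needs 1,4-addition rather than O-benzylation of phenolates by the salt, which release of 14 into an excess of preformed ylide at −78 °C should secure, and it needs one face of the o-quinone methide, which rests on the ylide alone because the racemic carbinol and any E/Z mixture of 14 converge on the same planar electrophile. Either oxygen flanking C3a would close to the same ring, so the one spent as the Boc trigger becomes O1 and the other stays as its MOM ether.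

Step 9
Reactants: 4 tert-butyl 5-bromo-2-formyl-3-(methoxymethoxy)phenyl carbonate; 17 4-tert-butoxystyrene
Product: 18 tert-butyl 5-[(E)-2-(4-tert-butoxyphenyl)ethenyl]-2-formyl-3-(methoxymethoxy)phenyl carbonate
Conditions: Pd2(dba)3 (1.5 mol%), [HP(t-Bu)3]BF4 (6 mol%), Cy2NMe (1.2 equiv), 1,4-dioxane, 23 to 40 °C
Reagents that add atoms: none
Why: Heck reaction of the electron-poor aryl bromide (para to the formyl group) with a bulky-phosphine zerovalent palladium catalyst should run near room temperature, so the aryl carbonate survives, and syn insertion followed by syn β-hydride elimination gives the E-stilbene.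

Step 10
Reactants: 16 (2R,3R)-6-bromo-dihydrobenzofuran; 18 stilbene aldehyde
Product: 20 tert-butyl 2-[[(2R,3R)-2-[2,4-bis(methoxymethoxy)phenyl]-3-[3,5-bis(methoxymethoxy)phenyl]-4-(methoxymethoxy)-2,3-dihydrobenzofuran-6-yl](hydroxy)methyl]-5-[(E)-2-(4-tert-butoxyphenyl)ethenyl]-3-(methoxymethoxy)phenyl carbonate (both carbinol epimers), via 6-lithio dihydrobenzofuran 19 (not isolated)
Conditions: n-BuLi (1.05 equiv), THF, −78 °C, 5 min; then 18, −78 °C; AcOH, −78 °C
Reagents that add atoms: none
Why: Bromine–lithium exchange at −78 °C should be faster than ortho-metalation between the MOM ethers or deprotonation at C3, and the aryllithium adds 1,2 to the aldehyde as in step 5; the carbinol forms as two epimers, which both lead to the same o-quinone methide in step 13.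

Step 11
Reactants: 21 4-(methoxymethoxy)benzaldehyde
Product: 22 [4-(methoxymethoxy)phenyl]methanol
Conditions: NaBH4 (0.5 equiv), MeOH, 0 °C
Reagents that add atoms: none
Why: Borohydride reduction of the aldehyde gives the benzylic alcohol.

Step 12
Reactants: 22 [4-(methoxymethoxy)phenyl]methanol; 11 (1S,4S,5S)-isothiocineole
Product: 23 (1S,4S,5S)-6-[4-(methoxymethoxy)benzyl]-4,7,7-trimethyl-6-thiabicyclo[3.2.1]octan-6-ium tetrafluoroborate (benzyl group exo on sulfur)
Conditions: 11 (1.1 equiv), i-Pr2NEt (1.3 equiv), Ms2O (1.1 equiv), CH2Cl2, −40 to 0 °C; then aq NaBF4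
Reagents that add atoms: sodium tetrafluoroborate, [Na+].F[B-](F)(F)F
Why: S-alkylation of the thioether by the benzylic mesylate formed in the flask, as in step 7, should give one sulfonium diastereomer.

Step 13
Reactants: 20 O-Boc carbinol (both epimers); 23 isothiocineolium tetrafluoroborate
Product: 27 (2R,3R)-6-[(E)-2-(4-tert-butoxyphenyl)ethenyl]-3-[(2R,3R)-2-[2,4-bis(methoxymethoxy)phenyl]-3-[3,5-bis(methoxymethoxy)phenyl]-4-(methoxymethoxy)-2,3-dihydrobenzofuran-6-yl]-4-(methoxymethoxy)-2-[4-(methoxymethoxy)phenyl]-2,3-dihydrobenzofuran, via sulfonium ylide 24 (not isolated), via o-quinone methide 25 (not isolated), via phenolate sulfonium betaine 26 (not isolated)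
Conditions: 23 (1.3 equiv), KN(SiMe3)2 (1.25 equiv), THF, −78 °C; then 20 (1.0 equiv); then KN(SiMe3)2 (1.05 equiv), −78 to −20 °C
Reagents that add atoms: none
Why: Proposed new method: the same [4+1] annulation as in step 8 (o-quinone methide 25 released from 20 by Boc transfer, 1,4-addition of ylide 24, 5-exo-tet closure of betaine 26 by the phenolate with loss of the sulfide; closest known types are the o-quinone methide/onium ylide [4+1] annulations and the isothiocineole-based asymmetric epoxidation), in which C2 and C3 of ring A should be set by the same sulfide in the same sense as in ring B because the resident stereocentres are remote, both carbinol epimers converging on one planar electrophile.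

Step 14
Reactants: 27 protected trimer
Product: 28 CNP0118407.2
Conditions: 3 M aq HCl, MeOH–THF, 45 °C, argon
Reagents that add atoms: none
Why: Acid solvolysis should remove the seven MOM acetals and the tert-butyl aryl ether in one operation, methanol trapping the liberated cations; any reversible ionisation at the benzylic C2–O bonds should re-close to the thermodynamically preferred trans rings, and no other stereocentre is touched.

**Compound list**

1 | 4-bromo-2,6-dimethoxybenzaldehyde | COc1cc(Br)cc(OC)c1C=O | starting material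
2 | 4-bromo-2,6-dihydroxybenzaldehyde | O=Cc1c(O)cc(Br)cc1O | intermediate
3 | 4-bromo-2-hydroxy-6-(methoxymethoxy)benzaldehyde | O=Cc1c(O)cc(Br)cc1OCOC | intermediate
4 | tert-butyl 5-bromo-2-formyl-3-(methoxymethoxy)phenyl carbonate | O=Cc1c(OC(=O)OC(C)(C)C)cc(Br)cc1OCOC | intermediate
5 | 5-bromobenzene-1,3-diol (5-bromoresorcinol) | Oc1cc(O)cc(Br)c1 | starting material
6 | 1-bromo-3,5-bis(methoxymethoxy)benzene | COCOc1cc(Br)cc(OCOC)c1 | intermediate
7 | 3,5-bis(methoxymethoxy)phenyllithium (not isolated) | [Li]c1cc(OCOC)cc(OCOC)c1 | intermediate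
8 | tert-butyl 5-bromo-2-[[3,5-bis(methoxymethoxy)phenyl](hydroxy)methyl]-3-(methoxymethoxy)phenyl carbonate, racemic | OC(c1cc(OCOC)cc(OCOC)c1)c1c(OC(=O)OC(C)(C)C)cc(Br)cc1OCOC | intermediate
9 | 2,4-bis(methoxymethoxy)benzaldehyde | O=Cc1ccc(OCOC)cc1OCOC | starting material
10 | [2,4-bis(methoxymethoxy)phenyl]methanol | OCc1ccc(OCOC)cc1OCOC | intermediate
11 | (1S,4S,5S)-4,7,7-trimethyl-6-thiabicyclo[3.2.1]octane (isothiocineole) | C[C@H]1CC[C@H]2C[C@@H]1SC2(C)C | starting material
12 | (1S,4S,5S)-6-[2,4-bis(methoxymethoxy)benzyl]-4,7,7-trimethyl-6-thiabicyclo[3.2.1]octan-6-ium tetrafluoroborate, benzyl group exo on sulfur | C[C@H]1CC[C@H]2C[C@@H]1[S@+](Cc1ccc(OCOC)cc1OCOC)C2(C)C.F[B-](F)(F)F | intermediate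
13 | sulfonium ylide of 12 (not isolated) | C[C@H]1CC[C@H]2C[C@@H]1[S@+]([CH-]c1ccc(OCOC)cc1OCOC)C2(C)C | intermediate
14 | 3-bromo-6-[[3,5-bis(methoxymethoxy)phenyl]methylidene]-5-(methoxymethoxy)cyclohexa-2,4-dien-1-one, o-quinone methide, E/Z not defined (not isolated) | O=C1C=C(Br)C=C(OCOC)C1=Cc1cc(OCOC)cc(OCOC)c1 | intermediate
15 | phenolate sulfonium betaine from 13 and 14 (not isolated) | C[C@H]1CC[C@H]2C[C@@H]1[S@+]([C@H](c1ccc(OCOC)cc1OCOC)[C@H](c1cc(OCOC)cc(OCOC)c1)c1c([O-])cc(Br)cc1OCOC)C2(C)C | intermediate
16 | (2R,3R)-6-bromo-2-[2,4-bis(methoxymethoxy)phenyl]-3-[3,5-bis(methoxymethoxy)phenyl]-4-(methoxymethoxy)-2,3-dihydrobenzofuran | Brc1cc(OCOC)c2c(c1)O[C@@H](c1ccc(OCOC)cc1OCOC)[C@@H]2c1cc(OCOC)cc(OCOC)c1 | intermediate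
17 | 1-tert-butoxy-4-ethenylbenzene (4-tert-butoxystyrene) | C=Cc1ccc(OC(C)(C)C)cc1 | starting material
18 | tert-butyl 5-[(E)-2-(4-tert-butoxyphenyl)ethenyl]-2-formyl-3-(methoxymethoxy)phenyl carbonate | O=Cc1c(OC(=O)OC(C)(C)C)cc(/C=C/c2ccc(OC(C)(C)C)cc2)cc1OCOC | intermediate
19 | 6-lithio derivative of 16 (not isolated) | [Li]c1cc(OCOC)c2c(c1)O[C@@H](c1ccc(OCOC)cc1OCOC)[C@@H]2c1cc(OCOC)cc(OCOC)c1 | intermediate
20 | O-Boc carbinol from 19 and 18, both epimers at the carbinol carbon | OC(c1cc(OCOC)c2c(c1)O[C@@H](c1ccc(OCOC)cc1OCOC)[C@@H]2c1cc(OCOC)cc(OCOC)c1)c1c(OC(=O)OC(C)(C)C)cc(/C=C/c2ccc(OC(C)(C)C)cc2)cc1OCOC | intermediate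
21 | 4-(methoxymethoxy)benzaldehyde | O=Cc1ccc(OCOC)cc1 | starting material
22 | [4-(methoxymethoxy)phenyl]methanol | OCc1ccc(OCOC)cc1 | intermediate
23 | (1S,4S,5S)-6-[4-(methoxymethoxy)benzyl]-4,7,7-trimethyl-6-thiabicyclo[3.2.1]octan-6-ium tetrafluoroborate, benzyl group exo on sulfur | C[C@H]1CC[C@H]2C[C@@H]1[S@+](Cc1ccc(OCOC)cc1)C2(C)C.F[B-](F)(F)F | intermediate
24 | sulfonium ylide of 23 (not isolated) | C[C@H]1CC[C@H]2C[C@@H]1[S@+]([CH-]c1ccc(OCOC)cc1)C2(C)C | intermediate
25 | o-quinone methide from 20, exocyclic E/Z not defined (not isolated) | O=C1C=C(/C=C/c2ccc(OC(C)(C)C)cc2)C=C(OCOC)C1=Cc1cc(OCOC)c2c(c1)O[C@@H](c1ccc(OCOC)cc1OCOC)[C@@H]2c1cc(OCOC)cc(OCOC)c1 | intermediate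
26 | phenolate sulfonium betaine from 24 and 25 (not isolated) | C[C@H]1CC[C@H]2C[C@@H]1[S@+]([C@H](c1ccc(OCOC)cc1)[C@H](c1cc(OCOC)c3c(c1)O[C@@H](c1ccc(OCOC)cc1OCOC)[C@@H]3c1cc(OCOC)cc(OCOC)c1)c1c([O-])cc(/C=C/c3ccc(OC(C)(C)C)cc3)cc1OCOC)C2(C)C | intermediate
27 | fully protected trimer (seven MOM ethers, one tert-butyl ether), both rings (2R,3R) | CC(C)(C)Oc1ccc(/C=C/c2cc(OCOC)c3c(c2)O[C@@H](c2ccc(OCOC)cc2)[C@@H]3c2cc(OCOC)c3c(c2)O[C@@H](c2ccc(OCOC)cc2OCOC)[C@@H]3c2cc(OCOC)cc(OCOC)c2)cc1 | intermediate
28 | CNP0118407.2 | Oc1ccc(/C=C/c2cc(O)c3c(c2)O[C@@H](c2ccc(O)cc2)[C@@H]3c2cc(O)c3c(c2)O[C@@H](c2ccc(O)cc2O)[C@@H]3c2cc(O)cc(O)c2)cc1 | target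

**Step count and risks**

Total step count: 14. Longest linear sequence: 8 steps (steps 1, 2, 3, 5, 8, 10, 13, 14).

Steps most likely to fail:

1. Step 8. Enantiomeric purity may erode if the C–C bond-forming addition of the semi-stabilised ylide shows poor simple diastereoselection or if the betaine epimerises or eliminates before ring closure; the salt may also be consumed by O-benzylation of phenolates. The fallback uses known chemistry, sets out from 10 and 8 and returns at 16. Alcohol 10 is converted into 2,4-bis(methoxymethoxy)benzyl chloride F1 (MsCl, Et3N, LiCl, THF, 0 °C) and then into [2,4-bis(methoxymethoxy)benzyl]magnesium chloride F2 (Mg, THF, 0 °C). Carbinol 8 is treated with 2.2 equiv of F2 (THF, −78 to 0 °C); the first equivalent triggers o-quinone methide formation and the second adds 1,4, giving racemic 5-bromo-2-[1-[3,5-bis(methoxymethoxy)phenyl]-2-[2,4-bis(methoxymethoxy)phenyl]ethyl]-3-(methoxymethoxy)phenol F3. Dehydrogenative ring closure with DDQ (CH2Cl2, 0 to 23 °C), the reaction type that turns 2′-hydroxyisoflavans into pterocarpans, removes hydride from the dialkoxybenzylic CH2 and lets the phenol close O1–C2 to the trans ring. This gives 16 together with the (2S,3S)-enantiomer of 16 F4, which is removed by preparative chromatography on a chiral stationary phase.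

2. Step 13. On the larger, styryl-extended o-quinone methide the ylide may lose facial control, add at the remote styryl terminus, or the betaine may undergo base-induced elimination. The fallback uses known chemistry, sets out from 20 and 22 and returns at 28. Carbinol 20 is oxidised (periodinane DMP, NaHCO3, CH2Cl2) to the O-Boc diaryl ketone F5. Alcohol 22 is converted into 4-(methoxymethoxy)benzyl chloride F6 (MsCl, Et3N, LiCl) and then into [4-(methoxymethoxy)benzyl]magnesium chloride F7 (Mg, THF). Addition of F7 (1.1 equiv, THF, −78 to 0 °C) to F5 gives, after Boc transfer, loss of tert-butyl carbonate and tautomerisation of the alkyl-substituted o-quinone methide, the 2-hydroxyaryl triarylethene F8 (E/Z mixture). Under the conditions of step 14 (3 M aq HCl, MeOH–THF, 45 °C) F8 should lose its protecting groups, and protonation of the hydroxystilbene unit at the diaryl carbon gives a p-quinone-methide-type cation at C2 that the ring A phenol closes to the trans ring. The product is 28 together with the ring A (2S,3S)-diastereomer F9, which is separated by preparative reversed-phase HPLC.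

3. Step 14. Removal of eight protecting groups may stall at partly protected stages, the liberated methoxymethyl and tert-butyl cations may alkylate the electron-rich resorcinol rings, and prolonged acid may open the benzylic C–O bonds. The fallback sets out from 27 and returns at 28. Treatment of 27 with TMSOTf and 2,2′-bipyridyl (CH2Cl2, 0 °C) exchanges the aryl MOM ethers and the tert-butyl ether for silyl ethers under buffered conditions, giving the octakis(trimethylsilyl) ether of 28 F10. Mild methanolysis (K2CO3, MeOH, 0 °C, argon) then frees the eight phenols without any Brønsted acid.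

Further compounds

F1 | step 8 | 2,4-bis(methoxymethoxy)benzyl chloride | ClCc1ccc(OCOC)cc1OCOC
F2 | step 8 | [2,4-bis(methoxymethoxy)benzyl]magnesium chloride | Cl[Mg]Cc1ccc(OCOC)cc1OCOC
F3 | step 8 | 5-bromo-2-[1-[3,5-bis(methoxymethoxy)phenyl]-2-[2,4-bis(methoxymethoxy)phenyl]ethyl]-3-(methoxymethoxy)phenol, racemic | Oc1cc(Br)cc(OCOC)c1C(Cc1ccc(OCOC)cc1OCOC)c1cc(OCOC)cc(OCOC)c1
F4 | step 8 | (2S,3S)-enantiomer of 16 | Brc1cc(OCOC)c2c(c1)O[C@H](c1ccc(OCOC)cc1OCOC)[C@H]2c1cc(OCOC)cc(OCOC)c1
F5 | step 13 | O-Boc diaryl ketone from 20 | O=C(c1cc(OCOC)c2c(c1)O[C@@H](c1ccc(OCOC)cc1OCOC)[C@@H]2c1cc(OCOC)cc(OCOC)c1)c1c(OC(=O)OC(C)(C)C)cc(/C=C/c2ccc(OC(C)(C)C)cc2)cc1OCOC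
F6 | step 13 | 4-(methoxymethoxy)benzyl chloride | ClCc1ccc(OCOC)cc1
F7 | step 13 | [4-(methoxymethoxy)benzyl]magnesium chloride | Cl[Mg]Cc1ccc(OCOC)cc1
F8 | step 13 | 2-hydroxyaryl triarylethene from F5 and F7, E/Z mixture at the trisubstituted alkene | Oc1cc(/C=C/c2ccc(OC(C)(C)C)cc2)cc(OCOC)c1C(=Cc1ccc(OCOC)cc1)c1cc(OCOC)c2c(c1)O[C@@H](c1ccc(OCOC)cc1OCOC)[C@@H]2c1cc(OCOC)cc(OCOC)c1
F9 | step 13 | diastereomer of 28 with (2S,3S) ring A | Oc1ccc(/C=C/c2cc(O)c3c(c2)O[C@H](c2ccc(O)cc2)[C@H]3c2cc(O)c3c(c2)O[C@@H](c2ccc(O)cc2O)[C@@H]3c2cc(O)cc(O)c2)cc1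
F10 | step 14 | octakis(trimethylsilyl) ether of 28 | C[Si](C)(C)Oc1ccc(/C=C/c2cc(O[Si](C)(C)C)c3c(c2)O[C@@H](c2ccc(O[Si](C)(C)C)cc2)[C@@H]3c2cc(O[Si](C)(C)C)c3c(c2)O[C@@H](c2ccc(O[Si](C)(C)C)cc2O[Si](C)(C)C)[C@@H]3c2cc(O[Si](C)(C)C)cc(O[Si](C)(C)C)c2)cc1
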